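## Retrosynthetic overview

1. The target is unmasked last by hydrolysis of two acetonides (7,8-diol and 3',4'-diol).
2. Ring A (pyran) and ring B (cyclohexenone) are formed together, in one intramolecular oxa-Diels–Alder reaction of a 1,3-diacylallene: O=C3–C4=C4a is the heterodiene and the C8a=C1 vinyl group the dienophile. No ring of the bicycle exists before this step, and it also sets C8a.
3. The allene arises in the flask from a hydroxy-ynone by oxidation and prototropic shift; the hydroxy-ynone comes from a lithium acetylide (C1, C4–C8a) and a side-chain enoyl Weinreb amide (C3–C4 bond).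
4. Both halves come from Seebach dioxolanone aldols: (R)-lactic acid + acrolein gives C7/C8; (S)-lactic acid + (S)-2-methylbutanal gives C3'/C4'/C5'. C4, C4a and C5 come from propargyl bromide.

Assumption: the target is exactly the stereoisomer of the given SMILES, (7S,8S,8aS) in the bicycle and (1'E,3'S,4'R,5'S) in the side chain. Atoms are numbered as in 1H-isochromen-6-one (C1, O2, C3–C8a), side chain C1'–C7'.

## Route

Step 1
Reactants: 1 (R)-lactic acid
Product: 2 (2R,5R)-2-tert-butyl-5-methyl-1,3-dioxolan-4-one (cis)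
Conditions: tBuCHO (1.3 equiv), TsOH·H2O (cat.), H2SO4 (cat.), pentane, reflux, Dean–Stark; recrystallisation from pentane/Et2O, −78 °C
Reagents that add atoms: pivalaldehyde, CC(C)(C)C=O
Why: Acid-catalysed acetalisation (Seebach self-regeneration of stereocentres); the cis acetal is the thermodynamic product (about 4:1) and is enriched to ≥96:4 by crystallisation, so the lactate centre fixes the new acetal centre as 2R.

Step 2
Reactants: 2 (2R,5R)-2-tert-butyl-5-methyl-1,3-dioxolan-4-one; 3 acrolein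
Product: 5 (2R,5S)-2-tert-butyl-5-[(1S)-1-hydroxyprop-2-en-1-yl]-5-methyl-1,3-dioxolan-4-one, via lithium enolate 4 (not isolated)
Conditions: LiN(iPr)2 (1.05 equiv), THF, −78 °C; 3 (1.2 equiv, freshly distilled), −78 °C, 30 min; AcOH, −78 °C
Reagents that add atoms: none
Why: Aldol addition of the Seebach dioxolanone enolate; the new bond forms anti to the tert-butyl group, which sets quaternary C7 as (S); a closed Zimmerman–Traxler chair with the vinyl group pointing away from the ring gives the (1S)-carbinol C8 (7,8-anti diol pattern), expected dr about 4–6:1, the minor epimer being removed by chromatography.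

Step 3
Reactants: 5 (2R,5S)-2-tert-butyl-5-[(1S)-1-hydroxyprop-2-en-1-yl]-5-methyl-1,3-dioxolan-4-one
Product: 7 methyl (4S,5S)-5-ethenyl-2,2,4-trimethyl-1,3-dioxolane-4-carboxylate, via diol ester 6 (not isolated)
Conditions: NaOMe (0.1 equiv), MeOH, 0 °C; then TsOH·H2O (0.25 equiv), evaporate; Me2C(OMe)2/acetone, rt
Reagents that add atoms: methanol, CO; 2,2-dimethoxypropane, COC(C)(C)OC
Why: Methoxide-catalysed transesterification of the acylal lactone expels pivalaldehyde, and acid-catalysed ketal exchange then ties the tertiary and secondary hydroxyls into an acetonide; no stereocentre is touched.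

Step 4
Reactants: 7 methyl (4S,5S)-5-ethenyl-2,2,4-trimethyl-1,3-dioxolane-4-carboxylate; 8 propargyl bromide
Product: 11 1-[(4R,5S)-5-ethenyl-2,2,4-trimethyl-1,3-dioxolan-4-yl]but-3-yn-1-ol (both carbinol epimers), via allenylmagnesium bromide 9 (not isolated), via aldehyde 10 (not isolated)
Conditions: 8, Mg, HgCl2 (cat.), Et2O, 0 °C (gives 9); 7, iBu2AlH (1.1 equiv), CH2Cl2, −78 °C; then 9 (2.5 equiv), −78 → 0 °C; aq. potassium sodium tartrate
Reagents that add atoms: none
Why: One-pot partial reduction/Grignard addition; the chelated aluminium hemiacetal of the α-alkoxy ester releases aldehyde 10 only as it is trapped, and the allenyl Grignard reacts by SE2′ to give the homopropargylic alcohol; the new carbinol centre forms unselectively and is erased by oxidation in step 11.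

Step 5
Reactants: 12 (S)-2-methylbutan-1-ol
Product: 13 (S)-2-methylbutanal
Conditions: 2,2,6,6-tetramethylpiperidin-1-oxyl (TEMPO, 1 mol%), KBr (10 mol%), NaOCl (1.1 equiv), NaHCO3, CH2Cl2/H2O, 0 °C; distil, use the same day
Reagents that add atoms: none
Why: Anelli oxidation (TEMPO/NaOCl) at buffered pH and 0 °C stops at the aldehyde without epimerising the α-stereocentre, which becomes C5'.

Step 6
Reactants: 14 (S)-lactic acid
Product: 15 (2S,5S)-2-tert-butyl-5-methyl-1,3-dioxolan-4-one (cis)
Conditions: tBuCHO (1.3 equiv), TsOH·H2O (cat.), H2SO4 (cat.), pentane, reflux, Dean–Stark; recrystallisation from pentane/Et2O, −78 °C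
Reagents that add atoms: pivalaldehyde, CC(C)(C)C=O
Why: Acid-catalysed acetalisation (Seebach self-regeneration of stereocentres) as in step 1, here in the enantiomeric series; the cis acetal (2S) is obtained by crystallisation.

Step 7
Reactants: 15 (2S,5S)-2-tert-butyl-5-methyl-1,3-dioxolan-4-one; 13 (S)-2-methylbutanal
Product: 17 (2S,5R)-2-tert-butyl-5-[(1R,2S)-1-hydroxy-2-methylbutyl]-5-methyl-1,3-dioxolan-4-one, via lithium enolate 16 (not isolated)
Conditions: LiN(iPr)2 (1.05 equiv), THF, −78 °C; 13 (1.3 equiv), −78 °C, 45 min; AcOH, −78 °C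
Reagents that add atoms: none
Why: Aldol addition of the Seebach dioxolanone enolate; attack anti to tert-butyl sets C3', and the Zimmerman–Traxler chair gives the (1R)-carbinol C4' (3',4'-anti), which is also the Felkin–Anh product for the (S)-aldehyde, so enolate and aldehyde preferences are matched.

Step 8
Reactants: 17 (2S,5R)-2-tert-butyl-5-[(1R,2S)-1-hydroxy-2-methylbutyl]-5-methyl-1,3-dioxolan-4-one
Product: 19 methyl (4R,5R)-5-[(2S)-butan-2-yl]-2,2,4-trimethyl-1,3-dioxolane-4-carboxylate, via diol ester 18 (not isolated)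
Conditions: NaOMe (0.1 equiv), MeOH, 0 °C; then TsOH·H2O (0.25 equiv), evaporate; Me2C(OMe)2/acetone, rt
Reagents that add atoms: methanol, CO; 2,2-dimethoxypropane, COC(C)(C)OC
Why: Transesterification of the acylal lactone followed by acetonide formation (ketal exchange), as in step 3; no stereocentre is touched.

Step 9
Reactants: 19 methyl (4R,5R)-5-[(2S)-butan-2-yl]-2,2,4-trimethyl-1,3-dioxolane-4-carboxylate; 20 N-methoxy-N-methyl-2-(triphenylphosphoranylidene)acetamide
Product: 22 (2E)-3-[(4S,5R)-5-[(2S)-butan-2-yl]-2,2,4-trimethyl-1,3-dioxolan-4-yl]-N-methoxy-N-methylprop-2-enamide, via aldehyde 21 (not isolated)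
Conditions: iBu2AlH (1.1 equiv), CH2Cl2, −78 °C; MeOH (2 equiv); then 20 (1.5 equiv), −78 → 40 °C
Reagents that add atoms: none
Why: One-pot partial reduction/Wittig olefination; the α-quaternary aldehyde cannot epimerise and the amide-stabilised ylide gives the (E)-alkene C1'=C2'.

Step 10
Reactants: 11 1-[(4R,5S)-5-ethenyl-2,2,4-trimethyl-1,3-dioxolan-4-yl]but-3-yn-1-ol; 22 (2E)-3-[(4S,5R)-5-[(2S)-butan-2-yl]-2,2,4-trimethyl-1,3-dioxolan-4-yl]-N-methoxy-N-methylprop-2-enamide
Product: 24 (1E)-1-[(4S,5R)-5-[(2S)-butan-2-yl]-2,2,4-trimethyl-1,3-dioxolan-4-yl]-7-[(4R,5S)-5-ethenyl-2,2,4-trimethyl-1,3-dioxolan-4-yl]-7-hydroxyhept-1-en-4-yn-3-one (both carbinol epimers), via dilithio derivative 23 (not isolated)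
Conditions: 11, n-BuLi (2.05 equiv), THF, −78 → −30 °C; 22 (0.9 equiv), −78 → −20 °C; AcOH, −78 °C
Reagents that add atoms: none
Why: Weinreb ketone synthesis with a lithium acetylide; the chelated tetrahedral adduct prevents over-addition and keeps the base-sensitive skipped ynone masked until the cold acidic quench, forming the C3–C4 bond.

Step 11
Reactants: 24 (1E)-1-[(4S,5R)-5-[(2S)-butan-2-yl]-2,2,4-trimethyl-1,3-dioxolan-4-yl]-7-[(4R,5S)-5-ethenyl-2,2,4-trimethyl-1,3-dioxolan-4-yl]-7-hydroxyhept-1-en-4-yn-3-one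
Product: 27 (7S,8S,8aS)-3-{(E)-2-[(4S,5R)-5-[(2S)-butan-2-yl]-2,2,4-trimethyl-1,3-dioxolan-4-yl]ethenyl}-7,8-O-isopropylidene-7,8-dihydroxy-7-methyl-8,8a-dihydro-1H-isochromen-6(7H)-one (bis-acetonide of the target), via ynedione 25 (not isolated), via diacylallene 26 (not isolated)
Conditions: Dess–Martin periodinane (1.3 equiv), NaHCO3, CH2Cl2, 0 °C → rt; filter through Celite, switch solvent; Et3N (5 mol%), 2,6-di-tert-butyl-4-methylphenol (cat.), dry PhMe (0.005 M), 80 °C
Reagents that add atoms: none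
Why: Proposed new method: the C5 methylene of ynedione 25 is α to the C6 ketone and propargylic to the ynone, so catalytic Et3N shifts it to 1,3-diacylallene 26, which has no further proton to tautomerise; its O=C3–C4=C4a unit is a strained, electron-poor 1-oxadiene whose sp terminus C4a is held next to the vinyl group by the cis-dioxolane, so an inverse-electron-demand intramolecular hetero-Diels–Alder reaction forms C4a–C8a and O2–C1, closing ring B and ring A together and leaving the second allene π-bond as C4a=C5 conjugated with the C6 ketone; C8a is set in the cycloaddition by a chair-like tether with the C7 methyl and the C8 oxygen pseudo-equatorial, which places H-8a trans to H-8 (8aS); the closest known reaction types are the Tietze domino Knoevenagel/intramolecular oxa-Diels–Alder reaction of alkylidene-1,3-dicarbonyls with unactivated alkenes and the [4+2] reactions of acylallenes as heterodienes.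

Step 12
Reactants: 27 bis-acetonide of the target
Product: 28 (7S,8S,8aS)-3-[(1E,3S,4R,5S)-3,4-dihydroxy-3,5-dimethylhept-1-en-1-yl]-7,8-dihydroxy-7-methyl-8,8a-dihydro-1H-isochromen-6(7H)-one (CNP0291643.5)
Conditions: AcOH/H2O/THF (4:1:1), 45 °C
Reagents that add atoms: none
Why: Acid-catalysed acetal hydrolysis removes both acetonides; the doubly vinylogous ester of ring A is protonated on the carbonyl oxygen rather than opened under these mild conditions, and no stereocentre is involved.

## Compound list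

1 | (R)-lactic acid | C[C@@H](O)C(=O)O | starting material
2 | (2R,5R)-2-tert-butyl-5-methyl-1,3-dioxolan-4-one | C[C@H]1O[C@@H](C(C)(C)C)OC1=O | intermediate
3 | acrolein | C=CC=O | starting material
4 | lithium enolate of 2 | [Li+].CC1=C([O-])O[C@H](C(C)(C)C)O1 | intermediate
5 | (2R,5S)-2-tert-butyl-5-[(1S)-1-hydroxyprop-2-en-1-yl]-5-methyl-1,3-dioxolan-4-one | C=C[C@H](O)[C@]1(C)O[C@@H](C(C)(C)C)OC1=O | intermediate
6 | methyl (2S,3S)-2,3-dihydroxy-2-methylpent-4-enoate | COC(=O)[C@@](C)(O)[C@@H](O)C=C | intermediate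
7 | methyl (4S,5S)-5-ethenyl-2,2,4-trimethyl-1,3-dioxolane-4-carboxylate | COC(=O)[C@@]1(C)OC(C)(C)O[C@H]1C=C | intermediate
8 | propargyl bromide | C#CCBr | starting material
9 | allenylmagnesium bromide | C=C=C[Mg]Br | intermediate
10 | (4S,5S)-5-ethenyl-2,2,4-trimethyl-1,3-dioxolane-4-carbaldehyde | O=C[C@@]1(C)OC(C)(C)O[C@H]1C=C | intermediate
11 | 1-[(4R,5S)-5-ethenyl-2,2,4-trimethyl-1,3-dioxolan-4-yl]but-3-yn-1-ol (both carbinol epimers) | C#CCC(O)[C@@]1(C)OC(C)(C)O[C@H]1C=C | intermediate
12 | (S)-2-methylbutan-1-ol | CC[C@H](C)CO | starting material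
13 | (S)-2-methylbutanal | CC[C@H](C)C=O | intermediate
14 | (S)-lactic acid | C[C@H](O)C(=O)O | starting material
15 | (2S,5S)-2-tert-butyl-5-methyl-1,3-dioxolan-4-one | C[C@@H]1O[C@H](C(C)(C)C)OC1=O | intermediate
16 | lithium enolate of 15 | [Li+].CC1=C([O-])O[C@@H](C(C)(C)C)O1 | intermediate
17 | (2S,5R)-2-tert-butyl-5-[(1R,2S)-1-hydroxy-2-methylbutyl]-5-methyl-1,3-dioxolan-4-one | CC[C@H](C)[C@@H](O)[C@@]1(C)O[C@H](C(C)(C)C)OC1=O | intermediate
18 | methyl (2R,3R,4S)-2,3-dihydroxy-2,4-dimethylhexanoate | COC(=O)[C@](C)(O)[C@H](O)[C@@H](C)CC | intermediate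
19 | methyl (4R,5R)-5-[(2S)-butan-2-yl]-2,2,4-trimethyl-1,3-dioxolane-4-carboxylate | COC(=O)[C@]1(C)OC(C)(C)O[C@@H]1[C@@H](C)CC | intermediate
20 | N-methoxy-N-methyl-2-(triphenylphosphoranylidene)acetamide | CON(C)C(=O)C=P(c1ccccc1)(c1ccccc1)c1ccccc1 | starting material
21 | (4R,5R)-5-[(2S)-butan-2-yl]-2,2,4-trimethyl-1,3-dioxolane-4-carbaldehyde | O=C[C@]1(C)OC(C)(C)O[C@@H]1[C@@H](C)CC | intermediate
22 | (2E)-3-[(4S,5R)-5-[(2S)-butan-2-yl]-2,2,4-trimethyl-1,3-dioxolan-4-yl]-N-methoxy-N-methylprop-2-enamide | CON(C)C(=O)/C=C/[C@]1(C)OC(C)(C)O[C@@H]1[C@@H](C)CC | intermediate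
23 | dilithio derivative (alkoxide/acetylide) of 11 | [Li+].[Li+].[C-]#CCC([O-])[C@@]1(C)OC(C)(C)O[C@H]1C=C | intermediate
24 | (1E)-1-[(4S,5R)-5-[(2S)-butan-2-yl]-2,2,4-trimethyl-1,3-dioxolan-4-yl]-7-[(4R,5S)-5-ethenyl-2,2,4-trimethyl-1,3-dioxolan-4-yl]-7-hydroxyhept-1-en-4-yn-3-one (both carbinol epimers) | CC[C@H](C)[C@H]1OC(C)(C)O[C@@]1(C)/C=C/C(=O)C#CCC(O)[C@@]2(C)OC(C)(C)O[C@H]2C=C | intermediate
25 | (6E)-7-[(4S,5R)-5-[(2S)-butan-2-yl]-2,2,4-trimethyl-1,3-dioxolan-4-yl]-1-[(4S,5S)-5-ethenyl-2,2,4-trimethyl-1,3-dioxolan-4-yl]hept-6-en-3-yne-1,5-dione | CC[C@H](C)[C@H]1OC(C)(C)O[C@@]1(C)/C=C/C(=O)C#CCC(=O)[C@@]2(C)OC(C)(C)O[C@H]2C=C | intermediate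
26 | (6E)-7-[(4S,5R)-5-[(2S)-butan-2-yl]-2,2,4-trimethyl-1,3-dioxolan-4-yl]-1-[(4S,5S)-5-ethenyl-2,2,4-trimethyl-1,3-dioxolan-4-yl]hepta-2,3,6-triene-1,5-dione (both allene epimers, interconverting) | CC[C@H](C)[C@H]1OC(C)(C)O[C@@]1(C)/C=C/C(=O)C=C=CC(=O)[C@@]2(C)OC(C)(C)O[C@H]2C=C | intermediate
27 | bis-acetonide of the target, (7S,8S,8aS), 7,8-O- and 3',4'-O-isopropylidene | CC[C@H](C)[C@H]3OC(C)(C)O[C@@]3(C)/C=C/C1=CC2=CC(=O)[C@@]4(C)OC(C)(C)O[C@H]4[C@@H]2CO1 | intermediate
28 | (7S,8S,8aS)-3-[(1E,3S,4R,5S)-3,4-dihydroxy-3,5-dimethylhept-1-en-1-yl]-7,8-dihydroxy-7-methyl-8,8a-dihydro-1H-isochromen-6(7H)-one (CNP0291643.5) | CC[C@H](C)[C@@H](O)[C@@](C)(O)/C=C/C1=CC2=CC(=O)[C@@](C)(O)[C@@H](O)[C@@H]2CO1 | target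

## Step count and risks

Total: 12 steps. Longest linear sequence: 7 steps (1, 2, 3, 4, 10, 11, 12; the branch 6, 7, 8, 9, 10, 11, 12 is equally long).

The three steps most likely to fail:

Step 11 is the main risk. The oxa-Diels–Alder reaction has to engage an unactivated monosubstituted alkene, and allene 26 can instead dimerise, add amine or adventitious water at C4a, or close as an allenyl vinyl ketone (Nazarov-type) if acid is present. The face selectivity at C8a is a prediction, not a precedent. The fallback sets out from 24 and comes back at 27, forming the rings one after the other. Pd(OAc)2 (5 mol%) and PPh3 (10 mol%) in benzene at 60 °C cycloisomerise the 1,7-enyne of 24 (alkyne C4≡C4a, alkene C8a=C1, Alder-ene type) and close ring B alone, giving the (E)-dienone alcohol F1. Irradiation at 365 nm with catalytic I2 turns the enone to the Z geometry, whose O=C3–C4=C4a–C8a=C1 oxatriene closes thermally by oxa-6π electrocyclisation to ring A, giving the 2H-pyran alcohol F2. Dess–Martin periodinane oxidises the C6 carbinol to the β,γ-unsaturated ketone F3, and catalytic 1,8-diazabicyclo[5.4.0]undec-7-ene moves the C4a=C8a double bond into conjugation (C4a=C5), protonating C8a under thermodynamic control to give 27.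

Step 2 is the second risk (the same reasoning applies to step 7). The selectivity at the carbinol carbon in dioxolanone aldols is only moderate, the sense is predicted from the chair model, and acrolein can polymerise. The fallback sets out from 5 obtained as an epimer mixture and comes back at 5. The mixture is oxidised with Dess–Martin periodinane to the single vinyl ketone (2R,5S)-5-acryloyl-2-tert-butyl-5-methyl-1,3-dioxolan-4-one F4. F4 is then reduced under reagent control with (R)-1-methyl-3,3-diphenyltetrahydro-1H,3H-pyrrolo[1,2-c][1,3,2]oxazaborole (Corey–Bakshi–Shibata catalyst, 20 mol%) and catecholborane at −78 °C. With the quaternary carbon as the large group this delivers the (1S)-carbinol 5.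

Step 10 is the third risk. The dianion is poorly soluble, and the skipped en-yn-one product isomerises with any base left at work-up. The fallback sets out from 22 and comes back at 25, changing the union from acylation to carbonyl addition. iBu2AlH (THF, −78 °C) reduces 22 to the (E)-enal F5. Dilithio derivative 23, made from 11 as before, adds to F5 to give the ene-yne diol F6 as a mixture of carbinol epimers. Dess–Martin periodinane then oxidises both secondary alcohols at once to ynedione 25, from which step 11 continues unchanged.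

## Further compounds

F1 | step 11 | (E)-dienone alcohol, ring B closed, exocyclic C8a=CH2 and C4a=C4 | CC[C@H](C)[C@H]3OC(C)(C)O[C@@]3(C)/C=C/C(=O)/C=C1\CC(O)[C@@]2(C)OC(C)(C)O[C@H]2C1=C
F2 | step 11 | 2H-pyran alcohol, rings A and B closed, C4a=C8a, C6 carbinol | CC[C@H](C)[C@H]3OC(C)(C)O[C@@]3(C)/C=C/C1=CC2=C(CO1)[C@@H]4OC(C)(C)O[C@]4(C)C(O)C2
F3 | step 11 | β,γ-unsaturated ketone, C6 ketone, C4a=C8a | CC[C@H](C)[C@H]3OC(C)(C)O[C@@]3(C)/C=C/C1=CC2=C(CO1)[C@@H]4OC(C)(C)O[C@]4(C)C(=O)C2
F4 | step 2 | (2R,5S)-5-acryloyl-2-tert-butyl-5-methyl-1,3-dioxolan-4-one | C=CC(=O)[C@]1(C)O[C@@H](C(C)(C)C)OC1=O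
F5 | step 10 | (2E)-3-[(4S,5R)-5-[(2S)-butan-2-yl]-2,2,4-trimethyl-1,3-dioxolan-4-yl]prop-2-enal | O=C/C=C/[C@]1(C)OC(C)(C)O[C@@H]1[C@@H](C)CC
F6 | step 10 | (1E)-1-[(4S,5R)-5-[(2S)-butan-2-yl]-2,2,4-trimethyl-1,3-dioxolan-4-yl]-7-[(4R,5S)-5-ethenyl-2,2,4-trimethyl-1,3-dioxolan-4-yl]hept-1-en-4-yne-3,7-diol (carbinol epimers) | CC[C@H](C)[C@H]1OC(C)(C)O[C@@]1(C)/C=C/C(O)C#CCC(O)[C@@]2(C)OC(C)(C)O[C@H]2C=C
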